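The intermediate is a fork, and you should reckon from that fork before you look at any computed curve.

all flasks: substrate 0.18 M; time 20 h
- dawn: partner 1.10 equiv
- dusk: partner 1.70 equiv
- noon: partner 2.50 equiv

    intermediate → side product (k1 = 0.00272 min⁻¹)
    partner → decomposed reagent (k2 = 7.66 × 10⁻⁴ min⁻¹)
    target ⇌ isomer of the product (K3 = 2.6, k3 = 0.00220 min⁻¹)
    substrate + partner → intermediate + released group (k4 = 0.0273 M⁻¹ min⁻¹)
    intermediate → target (k5 = 0.00162 min⁻¹)

- which of these there is most of at the end, counted by the substrate in it, dawn (intermediate / side product / target / isomer of the product / substrate)
- which of these there is most of at the end, counted by the substrate in it, dusk (intermediate / side product / target / isomer of the product / substrate)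
- which of these there is most of at the end, counted by the substrate in it, noon (intermediate / side product / target / isomer of the product / substrate)
- how much there is at the end of the one of these that leads, in percent of the substrate charged: dawn
- how much there is at the end of the one of these that leads, in percent of the substrate charged: dusk
- how much there is at the end of the one of these that leads, in percent of the substrate charged: noon

Two rates matter. The intermediate goes to the side product at 0.00272 min⁻¹ and to the target at 0.00162 min⁻¹, with half-lives of 4.2 h and 7.1 h, so the first exit is the faster. Both steps are first order in the intermediate, so their ratio, the selectivity factor, stays 1.68 at each moment, whatever the partner is doing. The fork share is 62.7%, the part of whatever leaves the intermediate that becomes side product.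

The exchange of target and isomer lies downstream and returns nothing to the fork, while decay of the partner changes how much reaches the fork, not how it splits. So work with the fraction left: side product equals the share times what remains after subtracting the substrate and intermediate left. Target and isomer together get 37.3% of that remainder, less than the side product. Neglecting the intermediate, the side product also passes the substrate once the substrate left falls under 38.5%.

By hand, I take dawn's charges as equal and the partner as stable, which leaves 14.5% of the substrate, under that tie. Neglecting the intermediate as well, I put the side product ahead in dawn, at 53.6%. Dusk and noon carry more partner, so I put them higher, but below the share.

The forecast gave 48%, 58.6% and 61.7% for dawn, dusk and noon, saying “The side product therefore leads in all three cases”.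

The side product leads, at 48.1% in dawn, 58.6% in dusk and 61.7% in noon, and dawn lies under my figure. With the step from partner to decomposed reagent struck out, dawn ends with 53.7% side product. As run, dawn keeps 20.4% substrate and 2.92% intermediate, and the share of the remainder is 48.1%.

Now take the neighbour of dusk charged with 0.680 equiv of partner. Its 45.4% substrate and 1.72% intermediate left give 33.2% by the share, and the substrate stands above the tie. The computed flask holds 33.2% side product, and the substrate leads.

All constants are made up, and the outcome is calculated.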